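In a one-step world the starting material consumed in the beta run by 20.0 min would stand as first product, 61.7%, yet the reading was 33.6%, so the meeting on the new flask opened with a different question: where does first product stop climbing?

| flask | starting material | reagent | remark | time |
|---|---|---|---|---|
| zeta | 0.12 M | 0.75 M | run made earlier |  |
| beta | 0.19 M | 0.75 M | run made earlier |  |
| flask | 0.25 M | 0.750 M |  | 20 min |

| run | time / min | first product / % | starting material / % |
|---|---|---|---|
| zeta | 1.50 | 7.0 | 92.3 |
| zeta | 4.00 | 16.6 | 80.5 |
| zeta | 8.00 | 25.6 | 65.5 |
| zeta | 20.0 | 34.7 | 36.0 |
| beta | 5.00 | 18.6 | 77.5 |
| beta | 10.0 | 27.7 | 59.4 |
| beta | 15.0 | 31.8 | 47.8 |
| beta | 20.0 | 33.6 | 38.3 |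

(readings scatter by 0.5 percentage points)

* equivalents of reagent to starting material, everything else as given, that leave most first product at 20 min
* the amount of first product then, in percent of the starting material charged
* the amount of first product with the amounts as given

- what was read earlier has a scatter of 0.5 percentage points, one standard deviation
- reactions considered so far: starting material + reagent -> first product; reagent + first product -> bis adduct; reagent + first product -> over-reaction product; first product <-> isomer of the product

The chair put the end state first, saying that first product is itself consumed and so must pass a top where making equals loss. The secretary then offered her own reckoning of how close the flask comes to that top. Over the beta run's last interval, from 15.0 min to 20.0 min, starting material fell at a pseudo-first-order rate of 0.0441 /min, while first product, judged by what starting material gave up and first product failed to gain, was lost at 0.0471 /min. Dividing the first by the second gave 0.937, the standstill ratio: the value of [first product]/[starting material] at which making equals loss, a kind of selectivity factor, from which [reagent] divides out for steps that use reagent on both sides, and a reading that carries the scatter of 0.5 percentage points on each figure. The beta run's own ratio at 20.0 min was 0.877, lower than the standstill ratio by 0.0600, a gap she did not claim these readings could establish, so she held that the flask too would be read close to its top, near the beta yield. The forecaster reported 32.8% (range 31.8% to 33.7%) for the flask as charged and 34.5% at 3.8 equiv, adding that “the maximum is flat”.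

The simulation gives 33.4% for the flask, and 34.2% at 3.72 equiv, each inside the forecast's range; with the other settings held, [reagent] has to reach 0.476 M or 1.60 M before the flask's answer moves by 5 points.

    starting material + reagent → first product (k = 0.0732 /M/min)
    reagent + first product → bis adduct (k = 0.0430 /M/min)
    reagent + first product → over-reaction product (k = 0.0175 /M/min)
    first product ⇌ isomer of the product (K = 0.321, k = 0.0552 /min)

In the flask at 20.0 min the ratio stood at 0.852, and the standstill ratio divided by it gives 1.10, beside a simulated 1.17 for making over using up, each step taken net. The neighbouring flask, charged with 1.9 M of reagent and read at 20.0 min, holds 8.70% starting material and 24.4% first product, a ratio of 2.80, so the same division gives 0.335 and reckons first product there as lost faster than it is made. That flask's first product stands lower than the 33.4% of the flask as charged, and of the starting material charged to it the most now stands as bis adduct, at 41.2%.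

All runs are calculated from invented constants, noise included.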